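## Retrosynthetic overview
1. The target comes from its octamethyl ether by a final global O-demethylation.
2. The key cut is the C–D biaryl bond, made last. Ring C acts as an ortho-electrophilic phenoxenium ion (a phenol oxidised by trivalent iodine), and ring D is plain 1,3,5-trimethoxybenzene. This step desymmetrises a symmetric A–O–B–O–C bis-phenol in which rings A and C are still identical.
3. The bis-phenol comes from a dialdehyde (CHO as masked OH, Baeyer–Villiger). The dialdehyde comes from 3,5-dibromoanisole (ring B) and two syringaldehydes (rings A and C) by a double Ullmann etherification.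
4. No ring is built, since all four benzene rings are bought. B–O–A and B–O–C are joined together first, then C–D.

Assumption: the SMILES has no stereocentre, and the tetra-ortho-substituted biaryl axis is not stereogenic because ring D is symmetric about it. The target is therefore achiral and no enantiocontrol is needed.

## Route

Step 1
Reactants: 1 1,3-dibromo-5-methoxybenzene (3,5-dibromoanisole); 2 syringaldehyde (4-hydroxy-3,5-dimethoxybenzaldehyde, 2.5 equiv)
Product: 4 4,4'-[(5-methoxy-1,3-phenylene)bis(oxy)]bis(3,5-dimethoxybenzaldehyde), via monoether bromide 3 (not isolated)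
Conditions: CuI (20 mol %), picolinic acid (40 mol %), K3PO4 (4.5 equiv), DMSO, 100 °C, Ar, 36 h
Reagents that add atoms: none
Why: This is an Ullmann-type copper-catalysed C–O coupling in which the hindered partner is the phenoxide and the unhindered meta-dibromide is the electrophile, a pairing for which CuI/picolinic acid tolerates 2,6-disubstituted phenols, and the first ether barely changes the second C–Br site, so both react; no stereocentre is formed.

Step 2
Reactants: 4 dialdehyde
Product: 6 4,4'-[(5-methoxy-1,3-phenylene)bis(oxy)]bis(3,5-dimethoxyphenol), via bis-formate 5 (not isolated)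
Conditions: mCPBA (3 equiv), CH2Cl2, 0 °C → rt; aq. NaHCO3 wash; crude 5 in MeOH, K2CO3 (0.2 equiv), rt, Ar
Reagents that add atoms: mCPBA, O=C(OO)c1cccc(Cl)c1
Why: In this Baeyer–Villiger (Dakin-type) oxidation the para-oxygenated trialkoxyaryl group migrates in the Criegee adduct faster than hydride, as it does for 3,4,5-trimethoxybenzaldehyde, the labile aryl formates are then methanolysed, and ring B and the diaryl ethers are inert to mCPBA at rt.

Step 3
Reactants: 6 bis-phenol; 7 1,3,5-trimethoxybenzene (10 equiv, excess recovered)
Product: 9 3-[3-(4-hydroxy-2,6-dimethoxyphenoxy)-5-methoxyphenoxy]-2,2',4,4',6'-pentamethoxybiphenyl-6-ol, via phenoxenium acetate 8 (not isolated)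
Conditions: PhI(OAc)2 (0.9 equiv, HFIP solution added over 1 h), anhydrous HFIP, 0 °C, Ar; chromatography, unreacted 6 recycled
Reagents that add atoms: none
Why: Proposed new method: ligand exchange of one phenol OH of 6 on PhI(OAc)2 and loss of PhI in ionising, non-nucleophilic HFIP gives the aryloxy-stabilised phenoxenium ion 8, an aromatic enolonium equivalent whose ortho carbon (alpha to the nascent C=O, normally as nucleophilic as a carbon of 7) is now electrophilic while the para carbon is blocked by O–ring B and flanked by two OMe groups, so excess 7 attacks the ortho CH in a Friedel–Crafts sense and tautomerisation restores the phenol; the two ortho sites are equivalent, the two remote phenol termini react independently (statistical mono-coupling, held by sub-stoichiometric oxidant), phenol oxidation is much faster than condensation of the iodane with 7, and no stereogenic axis arises because ring D is symmetric; the closest known reaction types are the hypervalent-iodine oxidative phenol–arene cross-coupling and the acid-promoted arylation of quinone monoacetals alpha to the carbonyl.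

Step 4
Reactants: 9 octamethyl ether
Product: 10 3-[3-hydroxy-5-(2,4,6-trihydroxyphenoxy)phenoxy]biphenyl-2,2',4,4',6,6'-hexol (target CNP0260439.0)
Conditions: BBr3 (16 equiv), CH2Cl2, −78 °C → rt, 18 h, Ar; ice-water; EtOAc extraction, Sephadex LH-20
Reagents that add atoms: none
Why: BBr3 ether cleavage (boron coordination, then bromide SN2 at methyl) removes all eight methyl groups, while the diaryl ether and biaryl bonds offer no sp3 carbon to attack, and staying at or below rt avoids acid-driven dibenzofuran closure of the 2,2'-dihydroxybiaryl; no stereo-element is involved.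

## Compound list
1 | 1,3-dibromo-5-methoxybenzene | COc1cc(Br)cc(Br)c1 | starting material
2 | syringaldehyde (4-hydroxy-3,5-dimethoxybenzaldehyde) | COc1cc(C=O)cc(OC)c1O | starting material
3 | monoether bromide, 4-(3-bromo-5-methoxyphenoxy)-3,5-dimethoxybenzaldehyde (formed in the flask) | COc1cc(Br)cc(Oc2c(OC)cc(C=O)cc2OC)c1 | intermediate
4 | 4,4'-[(5-methoxy-1,3-phenylene)bis(oxy)]bis(3,5-dimethoxybenzaldehyde) | COc1cc(Oc2c(OC)cc(C=O)cc2OC)cc(Oc2c(OC)cc(C=O)cc2OC)c1 | intermediate
5 | bis-formate, (5-methoxy-1,3-phenylene)bis(oxy-3,5-dimethoxy-4,1-phenylene) diformate (formed in the flask) | COc1cc(Oc2c(OC)cc(OC=O)cc2OC)cc(Oc2c(OC)cc(OC=O)cc2OC)c1 | intermediate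
6 | 4,4'-[(5-methoxy-1,3-phenylene)bis(oxy)]bis(3,5-dimethoxyphenol) | COc1cc(Oc2c(OC)cc(O)cc2OC)cc(Oc2c(OC)cc(O)cc2OC)c1 | intermediate
7 | 1,3,5-trimethoxybenzene | COc1cc(OC)cc(OC)c1 | starting material
8 | phenoxenium acetate, the 4-aryloxy-3,5-dimethoxyphenoxenium (O-aryl oxocarbenium dienone) ion of 6 as its acetate ion pair (formed in the flask) | COc1cc(Oc2c(OC)cc(O)cc2OC)cc([O+]=C2C(OC)=CC(=O)C=C2OC)c1.CC(=O)[O-] | intermediate
9 | 3-[3-(4-hydroxy-2,6-dimethoxyphenoxy)-5-methoxyphenoxy]-2,2',4,4',6'-pentamethoxybiphenyl-6-ol (achiral) | COc1cc(Oc2c(OC)cc(O)cc2OC)cc(Oc2c(OC)cc(O)c(-c3c(OC)cc(OC)cc3OC)c2OC)c1 | intermediate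
10 | 3-[3-hydroxy-5-(2,4,6-trihydroxyphenoxy)phenoxy]biphenyl-2,2',4,4',6,6'-hexol (achiral) | Oc1cc(Oc2c(O)cc(O)cc2O)cc(Oc2c(O)cc(O)c(-c3c(O)cc(O)cc3O)c2O)c1 | target

## Count and risks
Total steps: 4. Longest linear sequence: 4 (1 → 4 → 6 → 9 → 10).

**Step 3 (most likely to fail).** There are four risks:
- The iodane may be diverted by 7 into an iodonium salt.
- Ion 8 may collapse with loss of the ring B phenol if traces of water or acetate intervene.
- 6 may couple with itself.
- The mono-coupling is statistical, so about 30–40 % of 9 is realistic, more based on recovered 6.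

The fallback reverses which partner carries the reversed polarity. It sets out from 7, which is plumbated directly with Pb(OAc)4 (CHCl3, rt) to 2,4,6-trimethoxyphenyllead triacetate F4, an aryl-cation equivalent of ring D. Treating 6 with F4 (0.9 equiv) and pyridine in CHCl3 at 40 °C exchanges a phenoxide onto tetravalent lead. Ligand coupling (Pinhey arylation) then delivers the aryl group to the ortho carbon without ever oxidising the phenol. The route is rejoined at 9.

**Step 1.** Syringaldehyde phenoxide is both hindered and electron-poor, and it must couple twice. The fallback installs the para oxygen before the ether bonds, so that an electron-rich phenoxide is used.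
- It sets out from 2. A true Dakin oxidation (H2O2, NaOH, Ar) gives 2,6-dimethoxyhydroquinone F1.
- Alkylation at the less hindered, more acidic 4-OH (BnBr 1.0 equiv, K2CO3, acetone) gives 4-(benzyloxy)-2,6-dimethoxyphenol F2.
- Double CuI/picolinic acid coupling of F2 with 1 gives the bis(benzyl ether) 1,3-bis[4-(benzyloxy)-2,6-dimethoxyphenoxy]-5-methoxybenzene F3.
- Hydrogenolysis (H2, Pd/C, EtOAc/MeOH) rejoins the route at 6, bypassing step 2 as well.

**Step 4.** Eight cleavages must all go to completion, and the free decaphenol is polar, air-sensitive and hard to purify. The fallback is derivatise, purify, release. It sets out from 9. After the BBr3 cleavage and evaporation the crude phenol is not isolated but peracetylated (Ac2O, pyridine, rt) to the decaacetate F5. F5 is stable on silica and separates cleanly from under-cleaved material. Oxygen-free acid methanolysis (HCl generated from catalytic AcCl in MeOH, rt) then releases 10.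

## Further compounds
F1 | step 1 | 2,6-dimethoxybenzene-1,4-diol | COc1cc(O)cc(OC)c1O
F2 | step 1 | 4-(benzyloxy)-2,6-dimethoxyphenol | COc1cc(OCc2ccccc2)cc(OC)c1O
F3 | step 1 | 1,3-bis[4-(benzyloxy)-2,6-dimethoxyphenoxy]-5-methoxybenzene | COc1cc(Oc2c(OC)cc(OCc3ccccc3)cc2OC)cc(Oc2c(OC)cc(OCc3ccccc3)cc2OC)c1
F4 | step 3 | 2,4,6-trimethoxyphenyllead triacetate | COc1cc(OC)c([Pb](OC(C)=O)(OC(C)=O)OC(C)=O)c(OC)c1
F5 | step 4 | decaacetate of 10 | CC(=O)Oc1cc(Oc2c(OC(C)=O)cc(OC(C)=O)cc2OC(C)=O)cc(Oc2c(OC(C)=O)cc(OC(C)=O)c(-c3c(OC(C)=O)cc(OC(C)=O)cc3OC(C)=O)c2OC(C)=O)c1
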